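Ring C is disconnected at C2–C3 and C4–C4a, which leads back to an α-diazoketone of an O-aryl mandelic acid in which C2 still sits on the future carbonyl carbon C4. In one flask, photochemical Wolff rearrangement moves the O1-bearing stereocentre C2 with retention from C4 to the diazo carbon (C2–C3), and the resulting ketene, once activated by CF3CO2H, acylates C4a (C4–C4a). The step exploits the symmetric 3,5-dimethoxyphenoxy ring A, whose two equivalent ortho carbons are each activated by three oxygens and close a six-membered ring with the ketene carbon, and the configurational fidelity of the 1,2-shift. The stereocentre comes from an enantioselective O–H insertion.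

Key step: step 6

Remark (assumption): 2,3,4-trimethoxyphenylacetic acid and 3,5-dimethoxyphenol are taken as commercial. The sense of induction of the spiro-bisoxazoline ligand in step 3 is to be assigned in a first run, and the antipode that delivers the R ester is used.

Step 1
Reactants: 1 2-(2,3,4-trimethoxyphenyl)acetic acid
Product: 2 methyl 2-(2,3,4-trimethoxyphenyl)acetate
Conditions: MeOH, H2SO4 (cat.), reflux
Reagents that add atoms: methanol, CO
Why: Fischer esterification of an unhindered arylacetic acid in excess methanol should give the ester needed for diazo transfer.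

Step 2
Reactants: 2 methyl 2-(2,3,4-trimethoxyphenyl)acetate
Product: 3 methyl 2-diazo-2-(2,3,4-trimethoxyphenyl)acetate
Conditions: 4-acetamidobenzenesulfonyl azide (p-ABSA), DBU, MeCN, 0 °C → rt
Reagents that add atoms: 4-acetamidobenzenesulfonyl azide, CC(=O)Nc1ccc(cc1)S(=O)(=O)N=[N+]=[N-]
Why: Regitz diazo transfer, in which the benzylic ester enolate attacks the terminal nitrogen of the sulfonyl azide and the adduct collapses to the aryl diazoacetate and the sulfonamide.

Step 3
Reactants: 3 methyl 2-diazo-2-(2,3,4-trimethoxyphenyl)acetate, 4 3,5-dimethoxyphenol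
Product: 5 methyl (R)-2-(3,5-dimethoxyphenoxy)-2-(2,3,4-trimethoxyphenyl)acetate
Conditions: PdCl2(PhCN)2 (5 mol %), 7,7'-bis(4-phenyl-4,5-dihydrooxazol-2-yl)-1,1'-spirobiindane (Ph-SpiroBOX, 6 mol %), NaB[3,5-(CF3)2C6H3]4 (12 mol %), 5 Å MS, CHCl3, 30 °C
Reagents that add atoms: none
Why: Enantioselective carbene O–H insertion, a reaction type established for phenols with α-aryl-α-diazoacetates: the phenol oxygen attacks the carbene of divalent palladium and the chiral spiro ligand controls the face of the subsequent proton shift, which sets C2 as R.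

Step 4
Reactants: 5 methyl (R)-2-(3,5-dimethoxyphenoxy)-2-(2,3,4-trimethoxyphenyl)acetate
Product: 6 (R)-2-(3,5-dimethoxyphenoxy)-2-(2,3,4-trimethoxyphenyl)acetic acid
Conditions: LiOH·H2O (1.5 equiv), THF/H2O, 0 °C; then 1 M HCl to pH 3
Reagents that add atoms: lithium hydroxide, [Li+].[OH-]
Why: Saponification by acyl–oxygen cleavage should outrun enolisation of the ester at 0 °C, and the carboxylate formed is no longer enolisable, so C2 should keep its R configuration.

Step 5
Reactants: 6 (R)-2-(3,5-dimethoxyphenoxy)-2-(2,3,4-trimethoxyphenyl)acetic acid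
Product: 8 (R)-1-diazo-3-(3,5-dimethoxyphenoxy)-3-(2,3,4-trimethoxyphenyl)propan-2-one, via mixed carbonic anhydride 7 (not isolated)
Conditions: i-BuOCOCl, N-methylmorpholine, THF, −20 °C; then CH2N2 (Et2O, 3 equiv), −20 → 0 °C
Reagents that add atoms: diazomethane, C=[N+]=[N-]
Why: First half of an Arndt–Eistert sequence, in which diazomethane is acylated at the more electrophilic acyl carbon of the mixed carbonic anhydride, at low temperature and with a weak base so that the α-stereocentre is not enolised.

Step 6
Reactants: 8 (R)-1-diazo-3-(3,5-dimethoxyphenoxy)-3-(2,3,4-trimethoxyphenyl)propan-2-one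
Product: 11 (S)-5,7-dimethoxy-2-(2,3,4-trimethoxyphenyl)chroman-4-one, via ketene 9 (not isolated), via acyl trifluoroacetate 10 (not isolated)
Conditions: hν (390 nm LEDs), CH2Cl2 (0.01 M), −20 °C until 8 is consumed; light off, then CF3CO2H (1.5 equiv), −20 → 10 °C, same flask; aq. NaHCO3
Reagents that add atoms: none
Why: Excitation of 8 expels N2 while C2 migrates with retention from the acyl carbon to the diazo carbon (Wolff rearrangement, new C2–C3 bond) to give ketene 9; CF3CO2H then adds to the ketene to give the mixed anhydride 10, whose acyl carbon is attacked by an ortho carbon of ring A (Friedel–Crafts acylation, new C4–C4a bond) with release of CF3CO2H. The closest known types are the Arndt–Eistert homologation of α-stereogenic acids and the trifluoroacetic anhydride cyclisation of 3-aryloxypropanoic acids to chroman-4-ones, here combined in one flask. Ring C closes by a 6-exo-trig attack of the arene on the acyl carbon. No new stereocentre is formed: C2 is carried over from 8 because the 1,2-shift is suprafacial on the migrating carbon, and the descriptor changes from R to S only through the CIP priorities. The step needs acylation of ring A in preference to ring B, to the 2'-methoxy oxygen and to ketene dimerisation; the two ortho carbons of ring A are equivalent and each is ortho or para to three oxygens, ring B offers only a five-membered closure at a singly activated carbon, and high dilution should suppress dimerisation. The acid is added only after the diazoketone is gone and is kept dilute and cold so that neither the diazo group nor the benzylic C2–O1 bond should be attacked.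

Compound list
1 | 2-(2,3,4-trimethoxyphenyl)acetic acid | OC(=O)Cc1ccc(OC)c(OC)c1OC | starting material
2 | methyl 2-(2,3,4-trimethoxyphenyl)acetate | COC(=O)Cc1ccc(OC)c(OC)c1OC | intermediate
3 | methyl 2-diazo-2-(2,3,4-trimethoxyphenyl)acetate | COC(=O)C(=[N+]=[N-])c1ccc(OC)c(OC)c1OC | intermediate
4 | 3,5-dimethoxyphenol | COc1cc(O)cc(OC)c1 | starting material
5 | methyl (R)-2-(3,5-dimethoxyphenoxy)-2-(2,3,4-trimethoxyphenyl)acetate | COc1cc(OC)cc(c1)O[C@H](c1ccc(OC)c(OC)c1OC)C(=O)OC | intermediate
6 | (R)-2-(3,5-dimethoxyphenoxy)-2-(2,3,4-trimethoxyphenyl)acetic acid | COc1cc(OC)cc(c1)O[C@H](c1ccc(OC)c(OC)c1OC)C(=O)O | intermediate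
7 | (R)-2-(3,5-dimethoxyphenoxy)-2-(2,3,4-trimethoxyphenyl)acetic isobutyl carbonic anhydride (not isolated) | COc1cc(OC)cc(c1)O[C@H](c1ccc(OC)c(OC)c1OC)C(=O)OC(=O)OCC(C)C | intermediate
8 | (R)-1-diazo-3-(3,5-dimethoxyphenoxy)-3-(2,3,4-trimethoxyphenyl)propan-2-one | COc1cc(OC)cc(c1)O[C@H](c1ccc(OC)c(OC)c1OC)C(=O)C=[N+]=[N-] | intermediate
9 | (S)-3-(3,5-dimethoxyphenoxy)-3-(2,3,4-trimethoxyphenyl)prop-1-en-1-one, the ketene (not isolated) | COc1cc(OC)cc(c1)O[C@H](c1ccc(OC)c(OC)c1OC)C=C=O | intermediate
10 | (S)-3-(3,5-dimethoxyphenoxy)-3-(2,3,4-trimethoxyphenyl)propanoic trifluoroacetic anhydride (not isolated) | COc1cc(OC)cc(c1)O[C@H](c1ccc(OC)c(OC)c1OC)CC(=O)OC(=O)C(F)(F)F | intermediate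
11 | (S)-5,7-dimethoxy-2-(2,3,4-trimethoxyphenyl)chroman-4-one | COc1cc(OC)c2c(c1)O[C@H](c1ccc(OC)c(OC)c1OC)CC2=O | target

Total step count: 6. Longest linear sequence: 6 steps (1 → 11).

Steps most likely to fail

Step 6. The ketene may be lost by dimerisation, by capture through adventitious water or by the neighbouring 2'-methoxy oxygen before it is acylating. The acid may also ionise the benzylic C2–O1 bond, which the 2'- and 4'-methoxy groups of ring B activate, and so erode the configuration. Fallback: from 8, a Wolff rearrangement catalysed by PhCO2Ag and Et3N in THF/H2O traps the ketene at once as (S)-3-(3,5-dimethoxyphenoxy)-3-(2,3,4-trimethoxyphenyl)propanoic acid F1. This acid is isolated and cyclised in a separate Friedel–Crafts step with (CF3CO)2O in CH2Cl2 at 0 °C, which returns to the route at 11.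

Step 3. The carbene may alkylate a ring carbon of the very electron-rich phenol instead of its oxygen, and the ortho-methoxy group of the diazo ester may weaken facial discrimination. Fallback: from 3, oxidation with dimethyldioxirane in acetone at 0 °C gives methyl 2-oxo-2-(2,3,4-trimethoxyphenyl)acetate F2. Asymmetric transfer hydrogenation (RuCl(p-cymene)[TsDPEN], enantiomer as required for the S alcohol; HCO2H/Et3N) then gives methyl (S)-2-hydroxy-2-(2,3,4-trimethoxyphenyl)acetate F3. Mitsunobu etherification of this alcohol with 4 (PPh3, DIAD, toluene, 0 °C) proceeds with inversion at the carbinol carbon and returns to the route at 5.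

Step 5. The activated acid may enolise or form a ketene under the amine base, which would erode the configuration at C2. Fallback: from 6, the acid is converted under neutral conditions with 1-chloro-N,N,2-trimethylprop-1-en-1-amine (CH2Cl2, 0 °C) into (R)-2-(3,5-dimethoxyphenoxy)-2-(2,3,4-trimethoxyphenyl)acetyl chloride F4. This is added to excess ethereal CH2N2 at 0 °C with no amine present, a second equivalent of CH2N2 taking up the HCl, which returns to the route at 8.

Further compounds
F1 | step 6 | (S)-3-(3,5-dimethoxyphenoxy)-3-(2,3,4-trimethoxyphenyl)propanoic acid | COc1cc(OC)cc(c1)O[C@H](c1ccc(OC)c(OC)c1OC)CC(=O)O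
F2 | step 3 | methyl 2-oxo-2-(2,3,4-trimethoxyphenyl)acetate | COC(=O)C(=O)c1ccc(OC)c(OC)c1OC
F3 | step 3 | methyl (S)-2-hydroxy-2-(2,3,4-trimethoxyphenyl)acetate | O[C@@H](c1ccc(OC)c(OC)c1OC)C(=O)OC
F4 | step 5 | (R)-2-(3,5-dimethoxyphenoxy)-2-(2,3,4-trimethoxyphenyl)acetyl chloride | COc1cc(OC)cc(c1)O[C@H](c1ccc(OC)c(OC)c1OC)C(Cl)=O
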